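**Plan**

1. Germacranolide numbering is used: ring C1–C10, γ-lactone C6–O–C12(=O)–C11(=C13)–C7, C14 on C10, C15 on C4. Retrosynthetic cuts: the C14 acetate, the C8 methacrylate and the epoxide oxygen; C11=C13; the ring bond C9–C10; C8–C9; C6–C7; C1=C10.
2. Forward: geraniol supplies C1–C6 and C15 with the E C4=C5 bond. An iodo-Wittig reaction adds C10 and C14 as a (Z)-2-iodoallyl unit. An auxiliary-controlled succinate aldol joins C6–C7 and closes the γ-lactone (first ring). Diazomethane adds C9. A nickel-catalysed reductive coupling of the C10 vinyl iodide with the C9 bromide closes the ten-membered ring (second ring). C13, the esters and the epoxide (third ring) follow.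
3. Feature that allows the ring closure: C9 is a CH2 next to the oxygenated C8, and C10 is the fully substituted epoxide carbon bearing C14–O. C9 can therefore react as a radical from a primary halide (a C9 carbanion would expel the C8 oxygen), and C10 as the iodinated carbon of a 2-iodoallyl ether. The cis C1=C10 bond, the E C4=C5 bond and the trans-fused lactone at C6–C7 leave few free rotors between the two ends.
4. Stereochemistry: C6 and C7 from the (S)-4-benzyloxazolidinone (syn aldol, hence trans lactone); C8 from oxazaborolidine-catalysed reduction of a bromomethyl ketone; C4=C5 from geraniol; C1=C10 geometry from the Wittig step, retained in the coupling; C1 and C10 from a Sharpless epoxidation directed by the C14 hydroxyl.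
5. Helpers and their removal: oxazolidinone (off in step 9), triethylsilyl ether on O8 (off in step 15), tert-butyldiphenylsilyl ether on O14 (off in step 17). C13 is added only after ring closure, so no acrylate is present in the radical step.

Key step: step 13

Remark: geraniol, ethyl (triphenylphosphoranylidene)acetate, (4S)-4-benzyl-1,3-oxazolidin-2-one and methyl 4-chloro-4-oxobutanoate are taken as purchased; α/β descriptors assume the usual germacranolide drawing with H-7 α (lactone oxygen on C6 α, oxygen on C8 α).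

**Route**

Step 1
Reactants: 1 geraniol
Product: 2 triethyl{[(2E)-3,7-dimethylocta-2,6-dien-1-yl]oxy}silane (geranyl triethylsilyl ether)
Conditions: TESCl, imidazole, CH2Cl2, 0 °C to rt
Reagents that add atoms: chlorotriethylsilane, CC[Si](Cl)(CC)CC
Why: Imidazole-promoted silylation masks the C6 hydroxyl as a triethylsilyl ether that survives steps 2–5 and can later be oxidised directly to the aldehyde.

Step 2
Reactants: 2 geranyl triethylsilyl ether
Product: 3 (4E)-4-methyl-6-(triethylsilyloxy)hex-4-enal
Conditions: O3 (one equivalent, Sudan Red 7B end point), pyridine, CH2Cl2, −78 °C; then Me2S, −78 °C to rt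
Reagents that add atoms: ozone, [O-][O+]=O
Why: Chemoselective ozonolysis should cleave the remote trisubstituted alkene, which is more electron-rich than the C4=C5 alkene deactivated by the allylic oxygen, to give the C1 aldehyde with the E alkene intact.

Step 3
Reactants: 3 (4E)-4-methyl-6-(triethylsilyloxy)hex-4-enal; 4 ethyl (triphenylphosphoranylidene)acetate
Product: 6 ethyl (2Z,6E)-2-iodo-6-methyl-8-(triethylsilyloxy)octa-2,6-dienoate, via ethyl iodo(triphenylphosphoranylidene)acetate 5 (not isolated)
Conditions: 4, N-iodosuccinimide, CH2Cl2, −20 °C; then 3, −20 °C to rt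
Reagents that add atoms: N-iodosuccinimide, O=C1CCC(=O)N1I
Why: Iodination of the stabilised ylide followed by a Wittig reaction should place the ester trans to the chain (the usual preference of stabilised ylides), so iodine is cis to C2, which fixes the later cis C1=C10 geometry.

Step 4
Reactants: 6 ethyl (2Z,6E)-2-iodo-6-methyl-8-(triethylsilyloxy)octa-2,6-dienoate
Product: 7 (2Z,6E)-2-iodo-6-methyl-8-(triethylsilyloxy)octa-2,6-dien-1-ol
Conditions: i-Bu2AlH (DIBAL-H), CH2Cl2, −78 °C
Reagents that add atoms: none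
Why: 1,2-Reduction of the enoate by DIBAL-H at low temperature should give the C14 allylic alcohol without touching the vinyl iodide or the silyl ether.

Step 5
Reactants: 7 (2Z,6E)-2-iodo-6-methyl-8-(triethylsilyloxy)octa-2,6-dien-1-ol
Product: 8 tert-butyl{[(2Z,6E)-2-iodo-6-methyl-8-(triethylsilyloxy)octa-2,6-dien-1-yl]oxy}diphenylsilane
Conditions: TBDPSCl, imidazole, DMF, 0 °C to rt
Reagents that add atoms: tert-butyl(chloro)diphenylsilane, CC(C)(C)[Si](Cl)(c1ccccc1)c1ccccc1
Why: Standard silylation gives an acid-stable silyl ether on O14 that is orthogonal to the triethylsilyl ethers used on O6 and later on O8.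

Step 6
Reactants: 8 bis-silyl ether
Product: 9 (2E,6Z)-8-(tert-butyldiphenylsilyloxy)-7-iodo-3-methylocta-2,6-dienal
Conditions: (COCl)2, DMSO, CH2Cl2, −78 to −40 °C; then Et3N, −78 to 0 °C
Reagents that add atoms: none
Why: Swern conditions oxidise a primary triethylsilyl ether directly to the aldehyde (desilylation by the chlorosulfonium salt, then ylide fragmentation) while the tert-butyldiphenylsilyl ether is inert, so the E enal should form in one step.

Step 7
Reactants: 10 (4S)-4-benzyl-1,3-oxazolidin-2-one; 11 methyl 4-chloro-4-oxobutanoate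
Product: 12 methyl 4-[(4S)-4-benzyl-2-oxo-1,3-oxazolidin-3-yl]-4-oxobutanoate
Conditions: n-BuLi, THF, −78 °C; then 11, −78 to 0 °C
Reagents that add atoms: none
Why: N-Acylation of the lithiated oxazolidinone by the acid chloride gives the succinate imide for the Evans aldol reaction.

Step 8
Reactants: 12 succinate imide; 9 (2E,6Z)-8-(tert-butyldiphenylsilyloxy)-7-iodo-3-methylocta-2,6-dienal
Product: 14 (4S)-4-benzyl-3-{[(2R,3S)-2-[(1E,5Z)-7-(tert-butyldiphenylsilyloxy)-6-iodo-2-methylhepta-1,5-dien-1-yl]-5-oxooxolan-3-yl]carbonyl}-1,3-oxazolidin-2-one (ring substituents trans), via syn-aldol adduct 13 (not isolated)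
Conditions: Bu2BOTf, i-Pr2NEt, CH2Cl2, 0 °C; 9, −78 to 0 °C; pH 7 buffer, MeOH, H2O2, 0 °C; then PPTS (cat.), CH2Cl2, rt
Reagents that add atoms: none
Why: In this Evans syn-aldol reaction the Z boron enolate of the imide (the ester is not enolised) should add through a Zimmerman–Traxler chair on the face set by the (S)-benzyl auxiliary, fixing C7 and C6, and the C6 hydroxyl then closes onto the methyl ester to give the trans-disubstituted γ-lactone.

Step 9
Reactants: 14 lactone imide
Product: 15 (2R,3S)-2-[(1E,5Z)-7-(tert-butyldiphenylsilyloxy)-6-iodo-2-methylhepta-1,5-dien-1-yl]-5-oxooxolane-3-carboxylic acid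
Conditions: LiOH, H2O2, THF/H2O, 0 °C; Na2SO3 (aq); then 1 M HCl to pH 3
Reagents that add atoms: hydrogen peroxide, OO
Why: Lithium hydroperoxide attacks the exocyclic imide carbonyl selectively, releasing the C8 acid and the recoverable auxiliary, and C7 should not epimerise because the trans arrangement is also the stable one.

Step 10
Reactants: 15 lactone acid
Product: 18 (4S,5R)-4-(bromoacetyl)-5-[(1E,5Z)-7-(tert-butyldiphenylsilyloxy)-6-iodo-2-methylhepta-1,5-dien-1-yl]oxolan-2-one, via isobutyl carbonic mixed anhydride 16 (not isolated), via diazoketone 17 (not isolated)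
Conditions: i-BuOCOCl, N-methylmorpholine, THF, −15 °C; CH2N2 (Et2O), 0 °C; then 48% aq HBr, 0 °C
Reagents that add atoms: diazomethane, C=[N+]=[N-]; hydrogen bromide, Br
Why: Acylation of diazomethane by the mixed anhydride (first stage of an Arndt–Eistert sequence) adds C9 as a diazoketone, which HBr converts into the bromomethyl ketone with loss of nitrogen, and neither reagent should touch the lactone, the alkenes or the vinyl iodide.

Step 11
Reactants: 18 bromomethyl ketone
Product: 19 (4R,5R)-4-[(1R)-2-bromo-1-hydroxyethyl]-5-[(1E,5Z)-7-(tert-butyldiphenylsilyloxy)-6-iodo-2-methylhepta-1,5-dien-1-yl]oxolan-2-one (ring substituents trans as in 18)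
Conditions: (R)-2-methyl-CBS-oxazaborolidine (0.3 equiv), catecholborane, toluene, −78 °C
Reagents that add atoms: none
Why: In this Corey–Bakshi–Shibata reduction the (R)-oxazaborolidine should deliver hydride to the ketone face that puts the branched C7 group in the large position and CH2Br in the small one, setting the C8 carbinol under reagent control (R here, 8S once C9 is bonded to C10), and catecholborane does not hydroborate the alkenes.

Step 12
Reactants: 19 bromohydrin
Product: 20 (4S,5R)-4-[(1R)-2-bromo-1-(triethylsilyloxy)ethyl]-5-[(1E,5Z)-7-(tert-butyldiphenylsilyloxy)-6-iodo-2-methylhepta-1,5-dien-1-yl]oxolan-2-one (same configuration as 19)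
Conditions: TESOTf, 2,6-lutidine, CH2Cl2, −78 °C
Reagents that add atoms: triethylsilyl trifluoromethanesulfonate, CC[Si](CC)(CC)OS(=O)(=O)C(F)(F)F
Why: Silylation with a silyl triflate and a hindered pyridine protects O8 under non-basic conditions, before epoxide closure or lactone migration to O8 can occur.

Step 13
Reactants: 20 bromide/vinyl iodide
Product: 21 macrocyclic lactone: 14-(tert-butyldiphenylsilyloxy)-8α-(triethylsilyloxy)-13-norgermacra-1(10),4-dien-12,6α-olide (C4=C5 E; C1=C10 cis in the ring; H-6 β; H-7 α)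
Conditions: NiI2 (30 mol%), 4,4'-di-tert-butyl-2,2'-bipyridine (33 mol%), NaI (50 mol%), pyridine (30 mol%), Zn powder (4 equiv), N,N-dimethylacetamide, 25 °C, 20 added by syringe pump over 12 h (final 2 mM)
Reagents that add atoms: none
Why: Proposed new method: zerovalent nickel (from NiI2 and Zn) should insert into the C10–I bond with retention of the alkene geometry, the C9 bromide (iodide after exchange with NaI) should be reduced at nickel to the primary C9 radical, and capture of this radical by the vinylnickel of the same molecule followed by reductive elimination from trivalent nickel should form C9–C10; the closest known reaction type is the intermolecular nickel-catalysed reductive cross-electrophile coupling of alkenyl halides with primary alkyl bromides, which has not been used for a medium-ring closure. The ten-membered carbocycle closes by C(sp3)–C(sp2) reductive elimination from an eleven-membered nickelacycle, not by radical addition to an alkene. No stereocentre is formed: C8 keeps the configuration set in step 11 because C9 reacts as a radical and not as a carbanion, so the β-silyloxy group is not expelled, and the cis C1=C10 geometry is carried over from the vinyl iodide. The step needs ring closure to beat intermolecular coupling and simple reduction: syringe-pump addition keeps the substrate far more dilute than the catalyst, and the cis C1=C10 bond, the E C4=C5 bond and the trans-fused lactone hold C9 and C10 on the same side of a chain with few free rotors. It also needs chemoselectivity, which the substrate provides: only the sp2 iodide undergoes two-electron insertion, only the sp3 halide gives a radical, the lactone has no acrylate yet to trap that radical, and 5-exo attack of the radical on C5 would give a strained trans-fused bicyclo[3.3.0]octane.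

Step 14
Reactants: 21 macrocyclic lactone
Product: 24 14-(tert-butyldiphenylsilyloxy)-8α-(triethylsilyloxy)germacra-1(10),4,11(13)-trien-12,6α-olide (geometry and configuration as in 21), via Mannich base 22 (not isolated), via trimethylammonium iodide 23 (not isolated)
Conditions: LiN(i-Pr)2 (LDA), THF, −78 °C; CH2=NMe2+ I− (Eschenmoser's salt), −78 °C to rt; then MeI, MeOH, rt; then NaHCO3 (aq), EtOAc, rt
Reagents that add atoms: N,N-dimethylmethyleneiminium iodide (Eschenmoser's salt), C=[N+](C)C.[I-]
Why: The Eschenmoser α-methylenation (enolate Mannich reaction, N-methylation, β-elimination of trimethylamine) installs C13, the C11 stereocentre of the intermediates is destroyed in the elimination, and no acrylate or vinyl iodide is present when the strong base is used.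

Step 15
Reactants: 24 bis-silyl α-methylene lactone
Product: 25 14-(tert-butyldiphenylsilyloxy)-8α-hydroxygermacra-1(10),4,11(13)-trien-12,6α-olide
Conditions: PPTS, MeOH/CH2Cl2, 0 °C to rt
Reagents that add atoms: none
Why: Mild acid methanolysis should remove the secondary triethylsilyl ether selectively, because the tert-butyldiphenylsilyl ether on O14 is far more acid-stable.

Step 16
Reactants: 25 C8 alcohol
Product: 26 14-(tert-butyldiphenylsilyloxy)-8α-(methacryloyloxy)germacra-1(10),4,11(13)-trien-12,6α-olide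
Conditions: methacrylic anhydride, Et3N, DMAP (cat.), CH2Cl2, 0 °C to rt
Reagents that add atoms: methacrylic anhydride, C=C(C)C(=O)OC(=O)C(C)=C
Why: DMAP-catalysed acylation esterifies O8 with retention at C8 and, by capping O8, excludes lactone migration from O6 to O8.

Step 17
Reactants: 26 methacrylate silyl ether
Product: 27 14-hydroxy-8α-(methacryloyloxy)germacra-1(10),4,11(13)-trien-12,6α-olide
Conditions: HF·pyridine, pyridine, THF, 0 °C to rt
Reagents that add atoms: none
Why: Buffered fluoride desilylation frees the C14 allylic alcohol without conjugate addition to the two acrylate units.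

Step 18
Reactants: 27 allylic alcohol
Product: 28 (1R,10R)-1,10-epoxy-14-hydroxy-8α-(methacryloyloxy)germacra-4,11(13)-dien-12,6α-olide
Conditions: Ti(OiPr)4 (20 mol%), D-(−)-diethyl tartrate (25 mol%), t-BuOOH (decane), 4 Å molecular sieves, CH2Cl2, −20 °C
Reagents that add atoms: tert-butyl hydroperoxide, CC(C)(C)OO
Why: In this Sharpless asymmetric epoxidation the titanium tartrate binds the C14 allylic alcohol and delivers oxygen only to C1=C10, D-(−)-diethyl tartrate selecting the face that gives the 1R,10R epoxide (syn addition keeps C2 and C9 cis), while the electron-poor methylene groups and the undirected C4=C5 alkene should not react.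

Step 19
Reactants: 28 epoxy alcohol
Product: 29 target, (1R,10R)-14-acetoxy-1,10-epoxy-8α-(methacryloyloxy)germacra-4,11(13)-dien-12,6α-olide (1R,6R,7R,8S,10R; 4E)
Conditions: Ac2O, pyridine, DMAP (cat.), CH2Cl2, 0 °C
Reagents that add atoms: acetic anhydride, CC(=O)OC(C)=O
Why: Acetylation of the primary alcohol under mild base completes the target without disturbing the epoxide or the other esters.

**Compound list**

1 | geraniol | CC(C)=CCC/C(C)=C/CO | starting material
2 | geranyl triethylsilyl ether | CC(C)=CCC/C(C)=C/CO[Si](CC)(CC)CC | intermediate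
3 | (4E)-4-methyl-6-(triethylsilyloxy)hex-4-enal | O=CCC/C(C)=C/CO[Si](CC)(CC)CC | intermediate
4 | ethyl (triphenylphosphoranylidene)acetate | CCOC(=O)C=P(c1ccccc1)(c1ccccc1)c1ccccc1 | starting material
5 | ethyl iodo(triphenylphosphoranylidene)acetate | CCOC(=O)C(I)=P(c1ccccc1)(c1ccccc1)c1ccccc1 | intermediate
6 | ethyl (2Z,6E)-2-iodo-6-methyl-8-(triethylsilyloxy)octa-2,6-dienoate | CCOC(=O)/C(I)=C/CC/C(C)=C/CO[Si](CC)(CC)CC | intermediate
7 | (2Z,6E)-2-iodo-6-methyl-8-(triethylsilyloxy)octa-2,6-dien-1-ol | OC/C(I)=C/CC/C(C)=C/CO[Si](CC)(CC)CC | intermediate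
8 | tert-butyl{[(2Z,6E)-2-iodo-6-methyl-8-(triethylsilyloxy)octa-2,6-dien-1-yl]oxy}diphenylsilane | CC[Si](CC)(CC)OC/C=C(\C)CC/C=C(\I)CO[Si](c1ccccc1)(c1ccccc1)C(C)(C)C | intermediate
9 | (2E,6Z)-8-(tert-butyldiphenylsilyloxy)-7-iodo-3-methylocta-2,6-dienal | O=C/C=C(\C)CC/C=C(\I)CO[Si](c1ccccc1)(c1ccccc1)C(C)(C)C | intermediate
10 | (4S)-4-benzyl-1,3-oxazolidin-2-one | O=C1N[C@@H](Cc2ccccc2)CO1 | starting material
11 | methyl 4-chloro-4-oxobutanoate | COC(=O)CCC(Cl)=O | starting material
12 | methyl 4-[(4S)-4-benzyl-2-oxo-1,3-oxazolidin-3-yl]-4-oxobutanoate | COC(=O)CCC(=O)N1[C@@H](Cc2ccccc2)COC1=O | intermediate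
13 | syn-aldol adduct, methyl (3S,4R,5E,9Z)-3-{[(4S)-4-benzyl-2-oxo-1,3-oxazolidin-3-yl]carbonyl}-11-(tert-butyldiphenylsilyloxy)-4-hydroxy-10-iodo-6-methylundeca-5,9-dienoate | COC(=O)C[C@@H]([C@H](O)/C=C(\C)CC/C=C(\I)CO[Si](c1ccccc1)(c1ccccc1)C(C)(C)C)C(=O)N1[C@@H](Cc2ccccc2)COC1=O | intermediate
14 | trans-lactone imide, (4S)-4-benzyl-3-{[(2R,3S)-2-[(1E,5Z)-7-(tert-butyldiphenylsilyloxy)-6-iodo-2-methylhepta-1,5-dien-1-yl]-5-oxooxolan-3-yl]carbonyl}-1,3-oxazolidin-2-one | O=C(N1[C@@H](Cc2ccccc2)COC1=O)[C@H]1CC(=O)O[C@@H]1/C=C(\C)CC/C=C(\I)CO[Si](c1ccccc1)(c1ccccc1)C(C)(C)C | intermediate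
15 | (2R,3S)-2-[(1E,5Z)-7-(tert-butyldiphenylsilyloxy)-6-iodo-2-methylhepta-1,5-dien-1-yl]-5-oxooxolane-3-carboxylic acid | OC(=O)[C@H]1CC(=O)O[C@@H]1/C=C(\C)CC/C=C(\I)CO[Si](c1ccccc1)(c1ccccc1)C(C)(C)C | intermediate
16 | mixed anhydride of 15 with isobutyl carbonic acid | CC(C)COC(=O)OC(=O)[C@H]1CC(=O)O[C@@H]1/C=C(\C)CC/C=C(\I)CO[Si](c1ccccc1)(c1ccccc1)C(C)(C)C | intermediate
17 | diazoketone, (4S,5R)-4-(diazoacetyl)-5-[(1E,5Z)-7-(tert-butyldiphenylsilyloxy)-6-iodo-2-methylhepta-1,5-dien-1-yl]oxolan-2-one | [N-]=[N+]=CC(=O)[C@H]1CC(=O)O[C@@H]1/C=C(\C)CC/C=C(\I)CO[Si](c1ccccc1)(c1ccccc1)C(C)(C)C | intermediate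
18 | bromomethyl ketone, (4S,5R)-4-(bromoacetyl)-5-[(1E,5Z)-7-(tert-butyldiphenylsilyloxy)-6-iodo-2-methylhepta-1,5-dien-1-yl]oxolan-2-one | BrCC(=O)[C@H]1CC(=O)O[C@@H]1/C=C(\C)CC/C=C(\I)CO[Si](c1ccccc1)(c1ccccc1)C(C)(C)C | intermediate
19 | bromohydrin, (4R,5R)-4-[(1R)-2-bromo-1-hydroxyethyl]-5-[(1E,5Z)-7-(tert-butyldiphenylsilyloxy)-6-iodo-2-methylhepta-1,5-dien-1-yl]oxolan-2-one | BrC[C@H](O)[C@H]1CC(=O)O[C@@H]1/C=C(\C)CC/C=C(\I)CO[Si](c1ccccc1)(c1ccccc1)C(C)(C)C | intermediate
20 | bromide silyl ether, (4S,5R)-4-[(1R)-2-bromo-1-(triethylsilyloxy)ethyl]-5-[(1E,5Z)-7-(tert-butyldiphenylsilyloxy)-6-iodo-2-methylhepta-1,5-dien-1-yl]oxolan-2-one | BrC[C@H](O[Si](CC)(CC)CC)[C@H]1CC(=O)O[C@@H]1/C=C(\C)CC/C=C(\I)CO[Si](c1ccccc1)(c1ccccc1)C(C)(C)C | intermediate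
21 | 14-(tert-butyldiphenylsilyloxy)-8α-(triethylsilyloxy)-13-norgermacra-1(10),4-dien-12,6α-olide (C4=C5 E; C1=C10 cis in the ring) | CC[Si](CC)(CC)O[C@H]1C/C(CO[Si](c3ccccc3)(c3ccccc3)C(C)(C)C)=C\CC/C(C)=C/[C@H]2OC(=O)C[C@H]12 | intermediate
22 | Mannich base, 11-(dimethylaminomethyl) derivative of 21 (C11 not defined) | CC[Si](CC)(CC)O[C@H]1C/C(CO[Si](c3ccccc3)(c3ccccc3)C(C)(C)C)=C\CC/C(C)=C/[C@H]2OC(=O)C(CN(C)C)[C@H]12 | intermediate
23 | trimethylammonium iodide of 22 (C11 not defined) | CC[Si](CC)(CC)O[C@H]1C/C(CO[Si](c3ccccc3)(c3ccccc3)C(C)(C)C)=C\CC/C(C)=C/[C@H]2OC(=O)C(C[N+](C)(C)C)[C@H]12.[I-] | intermediate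
24 | 14-(tert-butyldiphenylsilyloxy)-8α-(triethylsilyloxy)germacra-1(10),4,11(13)-trien-12,6α-olide | CC[Si](CC)(CC)O[C@H]1C/C(CO[Si](c3ccccc3)(c3ccccc3)C(C)(C)C)=C\CC/C(C)=C/[C@H]2OC(=O)C(=C)[C@H]12 | intermediate
25 | 14-(tert-butyldiphenylsilyloxy)-8α-hydroxygermacra-1(10),4,11(13)-trien-12,6α-olide | O[C@H]1C/C(CO[Si](c3ccccc3)(c3ccccc3)C(C)(C)C)=C\CC/C(C)=C/[C@H]2OC(=O)C(=C)[C@H]12 | intermediate
26 | 14-(tert-butyldiphenylsilyloxy)-8α-(methacryloyloxy)germacra-1(10),4,11(13)-trien-12,6α-olide | C=C(C)C(=O)O[C@H]1C/C(CO[Si](c3ccccc3)(c3ccccc3)C(C)(C)C)=C\CC/C(C)=C/[C@H]2OC(=O)C(=C)[C@H]12 | intermediate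
27 | 14-hydroxy-8α-(methacryloyloxy)germacra-1(10),4,11(13)-trien-12,6α-olide | C=C(C)C(=O)O[C@H]1C/C(CO)=C\CC/C(C)=C/[C@H]2OC(=O)C(=C)[C@H]12 | intermediate
28 | (1R,10R)-1,10-epoxy-14-hydroxy-8α-(methacryloyloxy)germacra-4,11(13)-dien-12,6α-olide | C=C(C)C(=O)O[C@H]1C[C@]2(CO)O[C@@H]2CC/C(C)=C/[C@H]2OC(=O)C(=C)[C@H]12 | intermediate
29 | (1R,10R)-14-acetoxy-1,10-epoxy-8α-(methacryloyloxy)germacra-4,11(13)-dien-12,6α-olide | C=C(C)C(=O)O[C@H]1C[C@]2(COC(C)=O)O[C@@H]2CC/C(C)=C/[C@H]2OC(=O)C(=C)[C@H]12 | target

**Step count**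

Total: 19 steps. Longest linear sequence: 18 steps (steps 1–6 and 8–19); step 7 is a one-step side branch.

**Steps most likely to fail**

Step 13 (proposed new method). Intermolecular coupling to oligomers, loss of iodine from C10 by protonation, or simple reduction of the C9 halide may outrun ring closure. The fallback uses known reactions and runs from 20 back to 21. Halide exchange (NaI, acetone) gives the primary iodide F1. Radical borylation with bis(catecholato)diboron under blue light in DMF, which should leave the sp2 iodide alone, gives the catechol boronate F2. Pinacol and Et3N in the same flask convert it into the pinacol boronate F3, with C8 untouched. An intramolecular alkyl Suzuki–Miyaura coupling (Pd(dppf)Cl2, Ag2O, K2CO3, THF, 60 °C, high dilution) then closes C9–C10 and gives 21.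

Step 11. The C7 stereocentre may oppose the catalyst (mismatched pair), so that facial selectivity at C8 is poor. The fallback gives up selective reduction and resolves at the epoxide stage, from 18 back to 19. Luche reduction (NaBH4, CeCl3·7H2O, MeOH, −78 °C) gives the bromohydrin as a C8 epimer mixture F4. K2CO3 in acetone closes the terminal oxirane epimer mixture F5. Hydrolytic kinetic resolution with water and the cobalt salen acetate (salen)Co(OAc) leaves the 8R oxirane F6 and hydrolyses its epimer to the diol F7. The (R,R) catalyst is expected to be the right antipode by analogy with the resolution of propylene oxide. LiBr and AcOH reopen F6 at C9 to give 19.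

Step 18. The titanium Lewis acid may trigger transannular opening of the new epoxide by the C4=C5 alkene, or the tartrate may be mismatched with the facial bias of the ring. The fallback avoids Lewis acid and the directing group, from 27 to 29. Acetylation first (Ac2O, pyridine) gives the allylic acetate F8. Epoxidation with the dioxirane from the D-fructose-derived Shi ketone (KHSO5, K2CO3 buffer, MeCN/dimethoxymethane/water, 0 °C) should then oxidise C1=C10 under reagent control in a basic medium and give 29 directly. The sense is expected to be the one that gives the R,R oxide from 1-phenylcyclohexene.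

Further compounds
F1 | step 13 | primary iodide, (4S,5R)-4-[(1R)-2-iodo-1-(triethylsilyloxy)ethyl]-5-[(1E,5Z)-7-(tert-butyldiphenylsilyloxy)-6-iodo-2-methylhepta-1,5-dien-1-yl]oxolan-2-one | IC[C@H](O[Si](CC)(CC)CC)[C@H]1CC(=O)O[C@@H]1/C=C(\C)CC/C=C(\I)CO[Si](c1ccccc1)(c1ccccc1)C(C)(C)C
F2 | step 13 | catechol boronate at C9 (configuration as in 20) | c1ccc2OB(C[C@H](O[Si](CC)(CC)CC)[C@H]3CC(=O)O[C@@H]3/C=C(\C)CC/C=C(\I)CO[Si](c4ccccc4)(c4ccccc4)C(C)(C)C)Oc2c1
F3 | step 13 | pinacol boronate at C9 (configuration as in 20) | CC1(C)OB(C[C@H](O[Si](CC)(CC)CC)[C@H]2CC(=O)O[C@@H]2/C=C(\C)CC/C=C(\I)CO[Si](c3ccccc3)(c3ccccc3)C(C)(C)C)OC1(C)C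
F4 | step 11 | bromohydrin as a mixture of C8 epimers | BrCC(O)[C@H]1CC(=O)O[C@@H]1/C=C(\C)CC/C=C(\I)CO[Si](c1ccccc1)(c1ccccc1)C(C)(C)C
F5 | step 11 | terminal oxirane as a mixture of C8 epimers | C1OC1[C@H]2CC(=O)O[C@@H]2/C=C(\C)CC/C=C(\I)CO[Si](c3ccccc3)(c3ccccc3)C(C)(C)C
F6 | step 11 | 8R oxirane, (4S,5R)-4-[(2R)-oxiran-2-yl] lactone | C1O[C@@H]1[C@H]2CC(=O)O[C@@H]2/C=C(\C)CC/C=C(\I)CO[Si](c3ccccc3)(c3ccccc3)C(C)(C)C
F7 | step 11 | 1,2-diol from the unwanted C8 epimer | OC[C@@H](O)[C@H]1CC(=O)O[C@@H]1/C=C(\C)CC/C=C(\I)CO[Si](c1ccccc1)(c1ccccc1)C(C)(C)C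
F8 | step 18 | allylic acetate, 14-acetoxy-8α-(methacryloyloxy)germacra-1(10),4,11(13)-trien-12,6α-olide | C=C(C)C(=O)O[C@H]1C/C(COC(C)=O)=C\CC/C(C)=C/[C@H]2OC(=O)C(=C)[C@H]12
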